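The numbers in the tables are simulated for an exercise; the scatter is artificial.

Target, the product I want, reads 30% of the substrate charged in flask zeta at 30.0 min, and I must decide what to do with that flask next.

| setting | zeta | theta | flask |
|---|---|---|---|
| substrate | 0.50 M | 0.50 M | 0.50 M |
| partner | 1.2 equiv | 2.4 equiv | 1.20 equiv |
| temperature | 5 °C | 5 °C | 5 °C |
| remark | the very flask that is asked about, followed so far | run made earlier |  |
| time |  |  | 30 min |

- zeta (time / min: target / %): 2.00: 7; 6.00: 26; 10.0: 32; 15.0: 32; 25.0: 30; 30.0: 30
- theta (time / min: target / %): 1.00: 6; 1.50: 11; 2.50: 22; 4.00: 32; 8.00: 44; 12.0: 38

(scatter of a reading: 1.5 percentage points)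

* target, in percent of the substrate first charged, at 30 min
* what to do for the largest gain in target; "none" if nothing gains more than 2 percentage points (dusk / noon / winter / midnight / none)
* target present, in percent of the substrate first charged, after winter
* target present, in percent of the substrate first charged, after midnight

- dusk: at 30 min take out 90% of the by-product then present, then wait 1.0 h
- noon: change nothing and wait 1.0 h more
- winter: at 30 min add partner, 100% of the amount charged, then wait 1.0 h
- midnight: at 30 min raise the temperature by 10 K, then wait 1.0 h

- additions leave the volume as it is
- reactions considered so far: target <-> isomer of the product; substrate + partner <-> intermediate; intermediate <-> target + by-product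
- the earlier runs do not show what temperature does; that part of a forecast is a guess

Theta holds twice the partner of zeta, so I count each theta minute double. Theta at 1.00 min then meets zeta at 2.00 min, and they read 6% and 7%, a gap below the scatter of 1.5 percentage points. Zeta's rise ends near 10.0 min. I therefore carry one number, the reach: the time multiplied by the charged [partner], over that stall time multiplied by zeta's charged [partner].

For flask zeta at 30 min:

reach = 3.00

Zeta's readings went from 32% at a reach of 1 to 30% at this reach, so I expect nothing from noon and take about 30% for now. Reach gives no height, though: theta peaked at 44%, so the next run must change the flask and not the clock.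

The forecast gives 30% for now, 37% for winter and 28% for midnight, and it chooses dusk: “Dusk looks best, though not far ahead of winter.”

The flask gives 30.0%, 33.5% after winter and 43.1% after midnight. The best choice is midnight, with a gain of 13 points, against 3.5 points for winter, 3.4 points for dusk and 0.42 points for noon.

    target ⇌ isomer of the product (K = 1.80, k = 0.00220 /s, Ea = 86.0 kJ/mol, ΔH = −47.0 kJ/mol)
    substrate + partner ⇌ intermediate (K = 1.20 /M, k = 0.00660 /M/s, Ea = 65.0 kJ/mol, ΔH = 15.0 kJ/mol)
    intermediate ⇌ target + by-product (K = 5.40 M, k = 0.00690 /s, Ea = 86.0 kJ/mol, ΔH = −11.0 kJ/mol)
    (constants at 5 °C)

In flask zeta, target is nearly level, at 30.7% after 15.0 min and 30.0% after 30.0 min, yet substrate, the limiting reagent, has 20% left and isomer has grown from 30.6% to 46.4%. The half-life of target by its forward step to isomer, 5.3 min, is short against 30 min, and over these minutes material goes on to isomer while target stays nearly level.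

In a neighbour flask charged with 0.12 M of substrate, the reach at 30 min is 0.720, which zeta passes between its readings at 6.00 min and 10.0 min, so the reach points to 26% to 32% target. The neighbour gives 20.5% target, below zeta's 26% at 6.00 min, with 27.3% isomer, and substrate holds the largest share at 49.8%, so the reach overshoots in this neighbour.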